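# Kazinol B: synthesis plan by ortho-quinone methide/vinylchromene [4+2] annulation

## The problem

Kazinol B is a flavan. Ring A, a resorcinol unit with a free 7-OH, is fused to the dihydropyran ring C (O1, C2, C3, C4, C4a, C8a), and C2 carries ring B. Ring B is substituted at five of its six carbons: C1' holds C2, C2' a prenyl group, C3' a free hydroxyl, and C4' and C5' are bridged through O4' into a 2,2-dimethyl-2H-pyran, so that only C6' bears hydrogen. A pattern this dense has to be assembled by delivering each substituent to a position that is the only one open at the time, not by substitution on a finished arene. C2 is the only stereocentre, it is (S), and with no second centre in the molecule to steer it or to be steered by it, its configuration must come from a chiral catalyst or reagent. The same carbon is benzylic, bound to O1 and para to the ether oxygen O4', so acid can open the C2–O1 bond to a stabilised cation and racemise it; everything after its creation must be neutral, basic or only weakly acidic. The chromene and prenyl double bonds exclude hydrogenation and strong oxidants, the prenyl group cyclises onto the neighbouring 3'-OH under acid, and the two phenols must be told apart because only O3' is to be allylated. The feature that opens a short route is that ring C, O1–C2–C3–C4–C4a–C8a, is the formal [4+2] adduct of an ortho-quinone methide of ring A (O1=C8a–C4a=C4) and a vinyl group on ring B (C2=C3), and that O4', para to C1', makes that vinyl group a polarised, nucleophilic two-carbon partner.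

## Retrosynthesis

**20 to 19 (O7–acyl bond).** Kazinol B (20) is traced to its 7-O-pivalate 19. A base-labile acyl group is the one phenol protection whose removal spares the acid-labile C2–O1 ether and both alkenes; a benzyl ether would need hydrogenolysis, a methyl ether a Lewis acid, an acetal a protic acid. Nothing is simplified structurally, but the last step becomes a mild methanolysis. The pivalate also serves earlier, as an electron-withdrawing group on ring A and as the device that keeps O7 out of the O3' allylation.

**19 to 17, then 17 to 15 and 16 (C2'–CH2 bond, then O3'–C bond).** The prenyl C2'–CH2 bond is cut by a retro-Claisen rearrangement to the 1,1-dimethylallyl ether 17. The O3'–C bond of 17 is then cut to phenol 15 and tert-butyl 2-methylbut-3-en-2-yl carbonate (16).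
- Against direct C-prenylation: a Friedel–Crafts reaction needs acid and has C6' and ring A as competing sites.
- Against carrying the prenyl group from the start: a nucleophilic trisubstituted alkene would sit beside the quinone methide, and an ortho substituent would twist the vinyl group out of conjugation.
- For the rearrangement: of the two positions ortho to O3', only C2' bears hydrogen, so it is regiospecific and needs heat alone.
- Asked of the forward steps: the O-allylation must give the branched ether, and the shift must tolerate the crowded site between O3' and the flavanyl group.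

**15 to 14 (O3'–Si bond).** Phenol 15 comes from silyl ether 14. A tert-butyldimethylsilyl ether is removed by fluoride without loss of the pivalate, survives the 190 °C of chromene formation and the acid of the cycloaddition, and silences a phenol that would otherwise trap the quinone methide.

**14 to 3 and 12 (O1–C2 and C3–C4 bonds).** Ring C is opened by a retro-hetero-Diels–Alder reaction to 12, the vinylchromene, and ortho-quinone methide 13, which is generated in the flask from salicyl alcohol 3.
- Simplification: a flavan with 36 non-hydrogen atoms falls into two achiral pieces made in two and four steps, and the stereocentre is formed in the same event as the ring.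
- Against cutting O1–C2 alone: this needs a separately built, enantioenriched para-alkoxybenzylic alcohol that ionises easily on displacement.
- Against cutting O1–C8a: this needs an aryl halide and a metal-catalysed etherification.
- Against cutting C4–C4a: this needs Friedel–Crafts acid.
- For the [4+2] cut: it delivers C3 and C4 as CH2 groups directly, so no reduction is needed near two alkenes.
- Asked of the forward reaction: selection of the vinyl group over the chromene alkene, oxygen delivered to the aryl-bearing carbon, facial control at C2, and conditions under which 14 does not re-ionise.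
- Strengthening: a plain BINOL phosphoric acid is unlikely to dehydrate a primary benzylic alcohol below room temperature. The plan therefore uses the more acidic N-triflylphosphoramide of the same BINOL scaffold and relies on ring closure inside a contact ion pair for induction.

**12 to 11, 11 to 7, 7 to 6, 6 to 4 and 5.** The vinyl C=C bond of 12 is cut to aldehyde 11 (methylenation). The C4a–C4 bond of the chromene in 11 is cut by the retron of the propargyl ether rearrangement (through 8, 9 and 10) to aryl propargyl ether 7. Ether 7 goes back through phenol 6 to 3,4-dihydroxybenzaldehyde (4) and 3-chloro-3-methylbut-1-yne (5). The ring-forming position is fixed: in 7 the only free position ortho to O4' is C5'. The catechol oxygens are distinguished by acidity, since O4' is para to the formyl group. The 190 °C step is placed on a simple achiral aldehyde, where it costs nothing.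

**3 to 2, 2 to 1.** The benzylic alcohol of 3 comes from aldehyde 2 by reduction, and 2 from 2,4-dihydroxybenzaldehyde (1) by cutting the O4–acyl bond. The 2-OH of 1 is hydrogen-bonded to the formyl group, so acylation goes to O4 without further protection.

## Roads not taken

**Alternative 1:** Ring B itself is built in the key step. The C1'–C2' and C5'–C6' bonds are cut. C2' to C5' come from the pyrone half of 8-methoxy-2,2-dimethyl-7-prenyl-2H,5H-pyrano[4,3-b]pyran-5-one A2, and C1' and C6' from the terminal ynone 5-[2-bromo-4-(methoxymethoxy)phenyl]pent-1-yn-3-one A3. Heating pyranopyranone A2 with ynone A3 would give, by [4+2] cycloaddition and loss of CO2 from the adduct, the aryl ketone 3-[2-bromo-4-(methoxymethoxy)phenyl]-1-(8-methoxy-2,2-dimethyl-7-prenyl-2H-chromen-6-yl)propan-1-one A1. Enantioselective reduction of the ketone of A1 and an intramolecular aryl ether coupling at its bromide would then close ring C without substitution at C2.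
- Merits: the whole substitution pattern of ring B, prenyl included, is fixed by construction in one step, so that A1 already carries every ring-B substituent. The stereocentre comes from a ketone reduction of a well-understood kind, which is more secure than the stereocontrol of the chosen plan.
- Weak points: A2 is a doubly substituted bicyclic pyrone that needs a synthesis of its own. A3 is a terminal ynone that polymerises readily, and the cycloaddition needs high temperature in its presence. The O3' methyl ether of A1 must finally be cleaved beside a chromene, a prenyl group and a para-alkoxybenzylic ether, none of which tolerates the Lewis acids or hot thiolates that aryl methyl ethers require; the acetal on O7 needs acid as well.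
- Comparison: the chosen plan reaches the same pattern from 3,4-dihydroxybenzaldehyde by two rearrangements that each have only one open ortho position, ends with carbonate in methanol, and is much shorter. It sets these points against the better-founded stereocontrol of this alternative.

**Alternative 2:** Ring A is carried as a cyclohexane-1,3-dione and aromatised late. The O1–C8a bond is cut. The secondary benzylic hydroxyl of 4-[(3S)-3-aryl-3-hydroxypropyl]cyclohexane-1,3-dione A5, in which aryl stands for 8-silyloxy-2,2-dimethyl-7-prenylchromen-6-yl, condenses with the adjacent ring carbonyl to the vinylogous ester (2S)-2-aryl-2,3,4,4a,5,6-hexahydrochromen-7-one A4. The cyclohexenone ring of A4 is then dehydrogenated to the phenol of ring A.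
- Merits: the C2–O bond of A4 is never made by substitution at the stereocentre, so the configuration set in A5 by an asymmetric carbonyl reduction or addition is kept with certainty; no quinone methide is involved. In this respect it is safer than the chosen plan.
- Weak points: the condensation needs acid on a para-alkoxybenzylic alcohol that can ionise or eliminate. A5 requires a γ-alkylated dione and a separately built chiral side chain on a ring B that already carries prenyl, chromene and silyl ether, so the linear sequence is long. The aromatisation of A4 must oxidise a cyclohexenone next to a chromene, a prenyl group and the benzylic C2–H, which are exactly the sites that quinone oxidants and palladium dehydrogenation catalysts attack.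
- Comparison: the chosen plan has no oxidation step after the alkenes are in place and about half the step count. It accepts an unproven enantioselective step in exchange, and covers it with a fallback through known chemistry.

**Alternative 3:** The prenyl group and the dimethylpyran are both made at the end. The C2'–CH2 and C5'–CH bonds are cut together. Heating the bis-ether (2S)-2-{3-[(2-methylbut-3-en-2-yl)oxy]-4-[(2-methylbut-3-yn-2-yl)oxy]phenyl}chroman-7-yl pivalate A7 would trigger an allyl and a propargyl Claisen rearrangement and an oxa-6π closure to kazinol B 7-O-pivalate A6, which is the same compound as 19.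
- Merits: ring B of A7 needs no silyl group, and two ring-B operations merge into one, so that A6 is reached about two steps sooner at the end. On that count it is better than the chosen plan.
- Weak points: in A7 the allyl ether rearranges near 130 °C and the propargyl ether only near 180–190 °C, so the prenyl group, once in place beside the free 3'-OH, and the C2 centre are held at the higher temperature, where cyclisation of the prenyl group and loss of the tertiary ethers compete. The two different tertiary ethers of A7 must be placed one after the other on O3' and O4', which brings the protecting-group steps back. Neither ether of A7 would survive an acid-catalysed flavan synthesis, so the enantioselective construction of the flavan is left unsolved or made harder.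
- Comparison: the chosen plan performs the same two rearrangements separately, the hot one on a simple aldehyde and the mild one late, and arrives at the same pivalate A6 as its compound 19. It spends two extra steps on that control.

Key step: step 7

Assumption 1: the sense of induction of the new cycloaddition cannot be derived from precedent; the two catalyst antipodes are equally available, and the one that gives the (2S)-flavan is assigned by a pilot run.

Assumption 2: tert-butyl 2-methylbut-3-en-2-yl carbonate (16) is treated as a purchasable reagent.

## Route

Step 1
Reactants: 1 2,4-dihydroxybenzaldehyde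
Product: 2 4-formyl-3-hydroxyphenyl pivalate
Conditions: PivCl (1.05 equiv), Et3N, CH2Cl2, 0 °C
Reagents that add atoms: pivaloyl chloride, CC(C)(C)C(=O)Cl
Why: Regioselective esterification of a phenol with an acid chloride; the 4-OH, para to the formyl group, is the more acidic and is free, whereas the 2-OH is hindered and held in a hydrogen bond to the aldehyde.

Step 2
Reactants: 2 4-formyl-3-hydroxyphenyl pivalate
Product: 3 3-hydroxy-4-(hydroxymethyl)phenyl pivalate
Conditions: NaBH4, THF/MeOH, 0 °C; aq. NH4Cl
Reagents that add atoms: none
Why: Chemoselective NaBH4 reduction of an aldehyde; the hindered aryl pivalate is inert at 0 °C, and the neutral work-up keeps the salicyl alcohol from losing water prematurely.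

Step 3
Reactants: 4 3,4-dihydroxybenzaldehyde; 5 3-chloro-3-methylbut-1-yne
Product: 6 3-hydroxy-4-[(2-methylbut-3-yn-2-yl)oxy]benzaldehyde
Conditions: DBU (1.1 equiv), CuCl2·2H2O (1 mol %), MeCN, 0 °C
Reagents that add atoms: none
Why: Copper-catalysed etherification of a phenol with a tertiary propargylic chloride; the hydroxyl para to the formyl group is the more acidic, so one equivalent of DBU forms and alkylates the O4 phenoxide selectively.

Step 4
Reactants: 6 3-hydroxy-4-[(2-methylbut-3-yn-2-yl)oxy]benzaldehyde
Product: 7 3-[(tert-butyldimethylsilyl)oxy]-4-[(2-methylbut-3-yn-2-yl)oxy]benzaldehyde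
Conditions: TBSCl, imidazole, DMF, rt
Reagents that add atoms: tert-butyldimethylsilyl chloride, CC(C)(C)[Si](C)(C)Cl
Why: Standard silyl ether formation on a phenol with imidazole as base; the aldehyde and the alkyne are inert.

Step 5
Reactants: 7 3-[(tert-butyldimethylsilyl)oxy]-4-[(2-methylbut-3-yn-2-yl)oxy]benzaldehyde
Product: 11 8-[(tert-butyldimethylsilyl)oxy]-2,2-dimethyl-2H-chromene-6-carbaldehyde, via allenyl dienone 8 (not isolated), via allenylphenol 9 (not isolated), via vinyl quinone methide 10 (not isolated)
Conditions: PhNEt2, 190 °C
Reagents that add atoms: none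
Why: Thermal chromene synthesis from an aryl 1,1-dimethylpropargyl ether: the aromatic propargyl Claisen rearrangement goes to the only ortho position bearing hydrogen and gives 8, which enolises to 9; a [1,5]-hydrogen shift gives 10 and an oxa-6π electrocyclisation closes the pyran. The silyl ether blocks the other ortho position and the amine solvent keeps the medium free of acid.

Step 6
Reactants: 11 8-[(tert-butyldimethylsilyl)oxy]-2,2-dimethyl-2H-chromene-6-carbaldehyde
Product: 12 8-[(tert-butyldimethylsilyl)oxy]-6-ethenyl-2,2-dimethyl-2H-chromene
Conditions: Ph3PCH3Br, KOtBu, THF, 0 °C to rt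
Reagents that add atoms: methyltriphenylphosphonium bromide, C[P+](c1ccccc1)(c1ccccc1)c1ccccc1.[Br-]
Why: Wittig methylenation of an aryl aldehyde; the ylide is preformed with a slight deficit of KOtBu so that no free alkoxide meets the aryl silyl ether.

Step 7
Reactants: 3 3-hydroxy-4-(hydroxymethyl)phenyl pivalate; 12 8-[(tert-butyldimethylsilyl)oxy]-6-ethenyl-2,2-dimethyl-2H-chromene
Product: 14 (2S)-2-{8-[(tert-butyldimethylsilyl)oxy]-2,2-dimethyl-2H-chromen-6-yl}-3,4-dihydro-2H-chromen-7-yl pivalate, via ortho-quinone methide 13 (not isolated)
Conditions: 3,3'-bis(2,4,6-triisopropylphenyl)-1,1'-binaphthyl-2,2'-diyl N-(trifluoromethylsulfonyl)phosphoramide (5 mol %, as the antipode that leads to the 2S series), 5 Å MS, PhMe, 0 °C, slow addition of 3 (1.5 equiv); then Et3N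
Reagents that add atoms: none
Why: Proposed new method: the chiral acid, acting as proton donor to the benzylic hydroxyl and as acceptor for the phenolic proton, removes water from 3 (taken up by the sieves) and gives quinone methide 13 as a hydrogen-bonded contact ion pair with the chiral anion. The terminal CH2 of the vinyl group of 12, made nucleophilic by the para ring oxygen O4', adds to the exocyclic CH2 of 13 (C3–C4 bond), and the positive charge building at C2 is stabilised by that same oxygen. The phenolic oxygen, still hydrogen-bonded to the catalyst anion, then captures C2 in a 6-exo-trig closure (O1–C2 bond), so that ring C forms by an asynchronous inverse-demand oxa-[4+2] annulation. The closest known reaction types are chiral phosphoric acid- and N-triflylphosphoramide-catalysed [4+2] cycloadditions of C4-aryl ortho-quinone methides with styrenes, and thermal or achiral acid-promoted cycloadditions of the parent methylene quinone methide with styrenes that give racemic flavans; new here is enantiocontrol without a C4 substituent. The C2 stereocentre is set by the catalyst alone: the anion bridges the phenol and the benzylic cation in the closing step, and its 3,3'-aryl groups shield one face of the cation, which is why induction is expected although the CH2 terminus of 13 itself carries no stereochemical information. Regiochemistry follows from polarity, the nucleophilic alkene terminus meeting the electrophilic CH2 and oxygen going to the aryl-bearing carbon. The step needs selection of the vinyl group over the chromene C3=C4 bond, which is secured by the cis-disubstituted, neopentyl-flanked nature of the latter, and a silent O3', which the silyl ether provides. The pivalate makes 13 more electrophilic and O1 of 14 less basic, and together with low temperature, low catalyst loading and a cold amine quench it holds back re-ionisation of the C2–O1 bond.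

Step 8
Reactants: 14 (2S)-2-{8-[(tert-butyldimethylsilyl)oxy]-2,2-dimethyl-2H-chromen-6-yl}-3,4-dihydro-2H-chromen-7-yl pivalate
Product: 15 (2S)-2-(8-hydroxy-2,2-dimethyl-2H-chromen-6-yl)-3,4-dihydro-2H-chromen-7-yl pivalate
Conditions: Bu4NF, AcOH (1:1), THF, 0 °C
Reagents that add atoms: none
Why: Fluoride-induced cleavage of an aryl silyl ether; acetic acid protonates the phenoxide as it forms, so no acyl transfer from the pivalate can occur, and C2 is not touched.

Step 9
Reactants: 15 (2S)-2-(8-hydroxy-2,2-dimethyl-2H-chromen-6-yl)-3,4-dihydro-2H-chromen-7-yl pivalate; 16 tert-butyl 2-methylbut-3-en-2-yl carbonate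
Product: 17 (2S)-2-{2,2-dimethyl-8-[(2-methylbut-3-en-2-yl)oxy]-2H-chromen-6-yl}-3,4-dihydro-2H-chromen-7-yl pivalate
Conditions: Pd(PPh3)4 (5 mol %), THF, 0 °C to rt
Reagents that add atoms: none
Why: Tsuji–Trost-type decarboxylative O-allylation: zerovalent palladium ionises 16 to a 1,1-dimethyl-π-allyl complex with loss of CO2 and tert-butoxide, which deprotonates the phenol. The phenoxide attacks the more substituted allyl terminus under kinetic control, a known way to aryl 1,1-dimethylallyl ethers; O7 is masked and cannot compete.

Step 10
Reactants: 17 (2S)-2-{2,2-dimethyl-8-[(2-methylbut-3-en-2-yl)oxy]-2H-chromen-6-yl}-3,4-dihydro-2H-chromen-7-yl pivalate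
Product: 19 (2S)-2-[8-hydroxy-2,2-dimethyl-7-(3-methylbut-2-en-1-yl)-2H-chromen-6-yl]-3,4-dihydro-2H-chromen-7-yl pivalate, via Claisen dienone 18 (not isolated)
Conditions: o-xylene, 130 °C
Reagents that add atoms: none
Why: Aromatic Claisen rearrangement: the [3,3] shift through a chair transition state delivers the CH2 terminus to C7 of the chromene (C2' of ring B), the only ortho position bearing hydrogen, and dienone 18 tautomerises to the phenol. The gem-dimethyl group lowers the barrier so that moderate heat suffices, and no bond to C2 is involved, so the (2S) centre is carried through unchanged.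

Step 11
Reactants: 19 (2S)-2-[8-hydroxy-2,2-dimethyl-7-(3-methylbut-2-en-1-yl)-2H-chromen-6-yl]-3,4-dihydro-2H-chromen-7-yl pivalate
Product: 20 kazinol B, (2S)-2-[8-hydroxy-2,2-dimethyl-7-(3-methylbut-2-en-1-yl)-2H-chromen-6-yl]-3,4-dihydro-2H-chromen-7-ol
Conditions: K2CO3, MeOH (degassed), rt; aq. NH4Cl
Reagents that add atoms: none
Why: Base-mediated methanolysis (transesterification) of an aryl pivalate, in which K2CO3 serves only to generate methoxide; the alkenes and the C2 benzylic ether are inert to base, and exclusion of air protects the electron-rich phenols.

## Compound list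

1 | 2,4-dihydroxybenzaldehyde | O=Cc1ccc(O)cc1O | starting material
2 | 4-formyl-3-hydroxyphenyl pivalate | CC(C)(C)C(=O)Oc1ccc(C=O)c(O)c1 | intermediate
3 | 3-hydroxy-4-(hydroxymethyl)phenyl pivalate | CC(C)(C)C(=O)Oc1ccc(CO)c(O)c1 | intermediate
4 | 3,4-dihydroxybenzaldehyde | O=Cc1ccc(O)c(O)c1 | starting material
5 | 3-chloro-3-methylbut-1-yne | C#CC(C)(C)Cl | starting material
6 | 3-hydroxy-4-[(2-methylbut-3-yn-2-yl)oxy]benzaldehyde | C#CC(C)(C)Oc1ccc(C=O)cc1O | intermediate
7 | 3-[(tert-butyldimethylsilyl)oxy]-4-[(2-methylbut-3-yn-2-yl)oxy]benzaldehyde | C#CC(C)(C)Oc1ccc(C=O)cc1O[Si](C)(C)C(C)(C)C | intermediate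
8 | 5-[(tert-butyldimethylsilyl)oxy]-3-(3-methylbuta-1,2-dien-1-yl)-4-oxocyclohexa-1,5-diene-1-carbaldehyde (racemic) | CC(C)=C=CC1C=C(C=O)C=C(O[Si](C)(C)C(C)(C)C)C1=O | intermediate
9 | 3-[(tert-butyldimethylsilyl)oxy]-4-hydroxy-5-(3-methylbuta-1,2-dien-1-yl)benzaldehyde | CC(C)=C=Cc1cc(C=O)cc(O[Si](C)(C)C(C)(C)C)c1O | intermediate
10 | (3Z)-5-[(tert-butyldimethylsilyl)oxy]-3-(3-methylbut-2-en-1-ylidene)-4-oxocyclohexa-1,5-diene-1-carbaldehyde | CC(C)=C/C=C1/C=C(C=O)C=C(O[Si](C)(C)C(C)(C)C)C1=O | intermediate
11 | 8-[(tert-butyldimethylsilyl)oxy]-2,2-dimethyl-2H-chromene-6-carbaldehyde | CC1(C)C=Cc2cc(C=O)cc(O[Si](C)(C)C(C)(C)C)c2O1 | intermediate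
12 | 8-[(tert-butyldimethylsilyl)oxy]-6-ethenyl-2,2-dimethyl-2H-chromene | CC1(C)C=Cc2cc(C=C)cc(O[Si](C)(C)C(C)(C)C)c2O1 | intermediate
13 | 4-methylidene-3-oxocyclohexa-1,5-dien-1-yl pivalate | C=C1C=CC(OC(=O)C(C)(C)C)=CC1=O | intermediate
14 | (2S)-2-{8-[(tert-butyldimethylsilyl)oxy]-2,2-dimethyl-2H-chromen-6-yl}-3,4-dihydro-2H-chromen-7-yl pivalate | CC1(C)C=Cc2cc(cc(O[Si](C)(C)C(C)(C)C)c2O1)[C@@H]1CCc2ccc(OC(=O)C(C)(C)C)cc2O1 | intermediate
15 | (2S)-2-(8-hydroxy-2,2-dimethyl-2H-chromen-6-yl)-3,4-dihydro-2H-chromen-7-yl pivalate | CC1(C)C=Cc2cc(cc(O)c2O1)[C@@H]1CCc2ccc(OC(=O)C(C)(C)C)cc2O1 | intermediate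
16 | tert-butyl 2-methylbut-3-en-2-yl carbonate | C=CC(C)(C)OC(=O)OC(C)(C)C | starting material
17 | (2S)-2-{2,2-dimethyl-8-[(2-methylbut-3-en-2-yl)oxy]-2H-chromen-6-yl}-3,4-dihydro-2H-chromen-7-yl pivalate | CC1(C)C=Cc2cc(cc(OC(C)(C)C=C)c2O1)[C@@H]1CCc2ccc(OC(=O)C(C)(C)C)cc2O1 | intermediate
18 | (2S)-2-[2,2-dimethyl-7-(3-methylbut-2-en-1-yl)-8-oxo-7,8-dihydro-2H-chromen-6-yl]-3,4-dihydro-2H-chromen-7-yl pivalate (both C7 epimers of the dienone ring) | CC1(C)C=CC2=C(O1)C(=O)C(CC=C(C)C)C(=C2)[C@@H]1CCc2ccc(OC(=O)C(C)(C)C)cc2O1 | intermediate
19 | (2S)-2-[8-hydroxy-2,2-dimethyl-7-(3-methylbut-2-en-1-yl)-2H-chromen-6-yl]-3,4-dihydro-2H-chromen-7-yl pivalate | CC(C)=CCc1c([C@@H]2CCc3ccc(OC(=O)C(C)(C)C)cc3O2)cc2c(c1O)OC(C)(C)C=C2 | intermediate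
20 | kazinol B, (2S)-2-[8-hydroxy-2,2-dimethyl-7-(3-methylbut-2-en-1-yl)-2H-chromen-6-yl]-3,4-dihydro-2H-chromen-7-ol | CC(C)=CCc1c([C@@H]2CCc3ccc(O)cc3O2)cc2c(c1O)OC(C)(C)C=C2 | target

## Step count and risk

Total: 11 steps. Longest linear sequence: 9 steps (steps 3 to 11, from 3,4-dihydroxybenzaldehyde 4); the two-step branch from 1 joins at step 7.

**Step 7 (key step, Proposed new method).**
- What may go wrong: insufficient facial discrimination when the phenol closes onto the benzylic cation, because the methylene terminus of the quinone methide gives the catalyst little to hold.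
- Erosion of enantiomeric purity by reversible acid-induced opening of the C2–O1 bond of the product.
- Acid-induced oligomerisation of the electron-rich styrene or self-condensation of the quinone methide.
- Sluggish dehydration of a primary benzylic alcohol.
- Fallback (known chemistry), setting out from 3 and 12: the two are heated without catalyst in o-xylene at 160 °C in a sealed vessel. Thermal generation of the quinone methide and its [4+2] cycloaddition with a styrene is an established flavan synthesis and should give racemic 2-{8-[(tert-butyldimethylsilyl)oxy]-2,2-dimethyl-2H-chromen-6-yl}-3,4-dihydro-2H-chromen-7-yl pivalate F1. The enantiomers are separated by preparative chromatography on a cellulose tris(3,5-dimethylphenylcarbamate) stationary phase; the (2S)-enantiomer is 14, where the route is rejoined, and the (2R)-enantiomer F2 is set aside. Half of the material is lost, but every later step is unchanged.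

**Step 3.**
- What may go wrong: loss of regiocontrol (alkylation at O3 or at both oxygens) once the first phenoxide has reacted, and sequestration of the copper catalyst by the catecholate.
- Fallback, setting out from 4: both hydroxyls are silylated (TBSCl, imidazole, DMF) to 3,4-bis[(tert-butyldimethylsilyl)oxy]benzaldehyde F3. The silyl group para to the formyl group, whose phenoxide is the better leaving group, is removed selectively with Cs2CO3 in DMF/H2O at rt to give 3-[(tert-butyldimethylsilyl)oxy]-4-hydroxybenzaldehyde F4. This monophenol is alkylated with 5 (DBU, CuCl2·2H2O, MeCN, 0 °C) and gives 7 directly, where the route is rejoined.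

**Step 9.**
- What may go wrong: re-ionisation of the branched ether by the palladium catalyst with drift to the linear prenyl ether, C-allylation of the electron-rich ring, or slow reaction of a phenol flanked by the ring oxygen.
- Fallback, setting out from 15: the phenol is alkylated with 5 (DBU, CuCl2·2H2O, MeCN, 0 °C) to (2S)-2-{2,2-dimethyl-8-[(2-methylbut-3-yn-2-yl)oxy]-2H-chromen-6-yl}-3,4-dihydro-2H-chromen-7-yl pivalate F5. Its terminal alkyne is then half-hydrogenated (H2, Pd/CaCO3 poisoned with Pb(OAc)2, quinoline, EtOAc) to 17, where the route is rejoined. The terminal alkyne is reduced far faster than the hindered chromene alkene.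

**Step 10.**
- What may go wrong: loss of the tertiary allyl group as isoprene with return to the phenol; migration through the blocked ortho carbon to the para position, C5 of the chromene; cyclisation of the new prenyl group onto the adjacent hydroxyl on prolonged heating. All of these are favoured by the crowding between O3' and the flavanyl group.
- Fallback, setting out from 15 and bypassing 17: the sodium phenoxide (NaH, toluene) is treated with prenyl bromide at rt. C-alkylation of a phenoxide in a non-polar medium goes to the ortho position, and C2' is the only free one, so 19 is reached directly and the route is rejoined there. This fallback makes no compound outside the list, so the block below carries the entry F0 for it.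

## Further compounds

F1 | step 7 | racemic 2-{8-[(tert-butyldimethylsilyl)oxy]-2,2-dimethyl-2H-chromen-6-yl}-3,4-dihydro-2H-chromen-7-yl pivalate | CC1(C)C=Cc2cc(cc(O[Si](C)(C)C(C)(C)C)c2O1)C1CCc2ccc(OC(=O)C(C)(C)C)cc2O1
F2 | step 7 | (2R)-2-{8-[(tert-butyldimethylsilyl)oxy]-2,2-dimethyl-2H-chromen-6-yl}-3,4-dihydro-2H-chromen-7-yl pivalate | CC1(C)C=Cc2cc(cc(O[Si](C)(C)C(C)(C)C)c2O1)[C@H]1CCc2ccc(OC(=O)C(C)(C)C)cc2O1
F3 | step 3 | 3,4-bis[(tert-butyldimethylsilyl)oxy]benzaldehyde | O=Cc1ccc(O[Si](C)(C)C(C)(C)C)c(O[Si](C)(C)C(C)(C)C)c1
F4 | step 3 | 3-[(tert-butyldimethylsilyl)oxy]-4-hydroxybenzaldehyde | O=Cc1ccc(O)c(O[Si](C)(C)C(C)(C)C)c1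
F5 | step 9 | (2S)-2-{2,2-dimethyl-8-[(2-methylbut-3-yn-2-yl)oxy]-2H-chromen-6-yl}-3,4-dihydro-2H-chromen-7-yl pivalate | CC1(C)C=Cc2cc(cc(OC(C)(C)C#C)c2O1)[C@@H]1CCc2ccc(OC(=O)C(C)(C)C)cc2O1
F0 | step 10 | none | none
A1 | alternative 1 | 3-[2-bromo-4-(methoxymethoxy)phenyl]-1-[8-methoxy-2,2-dimethyl-7-(3-methylbut-2-en-1-yl)-2H-chromen-6-yl]propan-1-one | COc1c(CC=C(C)C)c(C(=O)CCc2ccc(OCOC)cc2Br)cc2C=CC(C)(C)Oc12
A2 | alternative 1 | 8-methoxy-2,2-dimethyl-7-(3-methylbut-2-en-1-yl)-2H,5H-pyrano[4,3-b]pyran-5-one | CC1(C)C=CC2=C(O1)C(OC)=C(CC=C(C)C)OC2=O
A3 | alternative 1 | 5-[2-bromo-4-(methoxymethoxy)phenyl]pent-1-yn-3-one | C#CC(=O)CCc1ccc(OCOC)cc1Br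
A4 | alternative 2 | (2S)-2-{8-[(tert-butyldimethylsilyl)oxy]-2,2-dimethyl-7-(3-methylbut-2-en-1-yl)-2H-chromen-6-yl}-2,3,4,4a,5,6-hexahydro-7H-chromen-7-one (both C4a epimers) | CC(C)=CCc1c(cc2C=CC(C)(C)Oc2c1O[Si](C)(C)C(C)(C)C)[C@@H]1CCC2CCC(=O)C=C2O1
A5 | alternative 2 | 4-[(3S)-3-{8-[(tert-butyldimethylsilyl)oxy]-2,2-dimethyl-7-(3-methylbut-2-en-1-yl)-2H-chromen-6-yl}-3-hydroxypropyl]cyclohexane-1,3-dione | CC(C)=CCc1c(cc2C=CC(C)(C)Oc2c1O[Si](C)(C)C(C)(C)C)[C@@H](O)CCC1CCC(=O)CC1=O
A6 | alternative 3 | kazinol B 7-O-pivalate | CC(C)=CCc1c(O)c2OC(C)(C)C=Cc2cc1[C@@H]1CCc2ccc(OC(=O)C(C)(C)C)cc2O1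
A7 | alternative 3 | (2S)-2-{3-[(2-methylbut-3-en-2-yl)oxy]-4-[(2-methylbut-3-yn-2-yl)oxy]phenyl}-3,4-dihydro-2H-chromen-7-yl pivalate | C#CC(C)(C)Oc1ccc(cc1OC(C)(C)C=C)[C@@H]1CCc2ccc(OC(=O)C(C)(C)C)cc2O1
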